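The closed, stirred vessel holds the gas at 0.42 mM, so we count what each flask has taken up. We assume that whatever is neither substrate nor single product has taken gas twice.

| setting | alpha | theta | winter | dusk | summer | spring | noon |
|---|---|---|---|---|---|---|---|
| substrate | 4.8 mM | 28 mM | 6.0 mM | 40 mM | 15 mM | 10 mM | 30 mM |
| gas | 0.42 mM (held) | 0.42 mM (held) | 0.42 mM (held) | 0.42 mM (held) | 0.42 mM (held) | 0.42 mM (held) | 0.42 mM (held) |
| remark | run made earlier | run made earlier |  |  |  |  |  |
| time |  |  | 20 h | 20 h | 20 h | 20 h | 20 h |

| run | time / h | single product / % | substrate / % |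
|---|---|---|---|
| alpha | 1.33 | 25.2 | 70.7 |
| alpha | 4.00 | 47.4 | 31.0 |
| alpha | 8.00 | 41.1 | 9.3 |
| alpha | 10.0 | 32.5 | 4.4 |
| alpha | 15.0 | 14.3 | 1.5 |
| alpha | 20.0 | 5.5 | 0.1 |
| theta | 1.50 | 12.8 | 87.3 |
| theta | 2.50 | 19.8 | 78.5 |
| theta | 4.00 | 29.3 | 66.0 |
| theta | 8.00 | 44.3 | 40.6 |
| theta | 12.0 | 48.6 | 22.6 |
| theta | 20.0 | 32.8 | 4.6 |

(readings scatter by 0.5 percentage points)

* ranking by amount of single product, in percent of the substrate charged, from high to low, at 20 h (winter / dusk / summer / spring / noon)
* the amount of single product, in percent of the substrate charged of the flask you put first, at 20 h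
* the amount of single product, in percent of the substrate charged of the flask you put last, at 20 h

- at the start none of the gas is in solution

1. The zero of the scale. We give each substrate 2 equal sites, a selectivity factor of 0.5. Let x, the fill, be gas taken up over 2 times the substrate charged. Single product is then 2x(1 − x), which tops out at 50.0% and falls beyond x = 0.5.

2. Calibration. Theta at 12.0 h reads 48.6% where the scale, from its substrate reading, gives 49.9%. Reading over scale is 0.974, our scale ratio.

3. Upper bound. Theta took up 44.2 mM by 20.0 h. We take it that dusk, charged at 40 mM, takes at least as much, so its fill is at least 0.553, which past x = 0.5 gives at most 48.2%.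

4. Lower bound. We take theta's early rate, 2.71 mM/h over 4.00 h, as dusk's ceiling for 20 h, which gives a fill of at most 0.677 and at least 42.6%.

5. Tightened. Theta's rate over 8.00 h, 2.61 mM/h, gives fill 0.652, so we commit to 44.2%. At equal uptake a lighter charge has the higher fill, and we reckon dusk already beyond x = 0.5, so we rank by falling charge and put winter, charged close to alpha, near alpha's 5.5% at 20.0 h.

6. The forecast says dusk > noon > summer > spring > winter, top 43%, low 6.3%, on the ground that “Product yield therefore depends mostly on conversion”. Its top lies inside our bracket and below our 44.2%.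

7. The flask gives dusk > noon > summer > spring > winter, top 44.8%, low 6.28%. That top, dusk's, also lies inside our bracket.

    substrate + reagent → other mono adduct (k = 34.1 /M/h)
    reagent + other mono adduct → bis adduct (k = 1860 /M/h)
    substrate → decomposition product (k = 6.96 × 10⁻⁴ /h)
    substrate + reagent → single product (k = 972 /M/h)
    gas ⇌ reagent, rate k5*(csat - [reagent]) (kL = 8.20 /h)
    reagent + single product → bis adduct (k = 484 /M/h)

Reagent + single product runs at 0.481 of substrate + reagent to both mono adducts taken together, near the statistical 0.5. Dusk at 20.0 h has 12.2% substrate left, a fill on the scale of 0.651, and the ratio 0.974 turns that into 44.3%, where dusk holds 44.8% single product. The neighbour, winter read at 5.00 h, has 26% substrate left, a fill on the scale of 0.492. The same ratio gives 48.7%, and that flask holds 48.9% single product.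

The numbers in the tables were generated by integration for an exercise; scatter was added.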